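The route rests on cutting ring A, the central benzene ring, at its adjacent carbons C6 and C1. C6 carries the arylethynyl group and C1 the carbon that becomes the methylidene carbon, next to C2, which carries ring C in the target and is held as an acetal oxygen. That oxygen polarises a C1–C6 aryne, so a copper acetylide enters at C6 and CO2 at C1 in one operation, giving both carbon–carbon bonds without closing a ring. The aryne precursor is an ortho-silyl aryl triflate of ring A with a tetrahydropyranyl ether at C2 and a silyl-protected CH2OH at C5. All later phenols travel as methoxymethyl ethers and are released in one acidic final step.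

Key step: step 9

Remarks on the chemistry
- Ring A numbering: C1 bears the methylidene carbon, C2 ring C (the 2,4-dihydroxyphenyl ring), C5 the CH2OH group, C6 the alkyne.
- C2–O is a tetrahydropyranyl acetal so that mild acid unmasks it. A boron halide at that stage could add across the ortho-alkynyl benzoate with lactonisation and would strip the other ethers.
- C5–CH2O is a silyl ether because an ester there would not survive s-BuLi and LiAlH4 on the way to the aryne precursor.
- The remaining phenols are methoxymethyl ethers because a closing BBr3 demethylation would turn the free benzylic alcohol into a bromide.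
- The acetal carbon of the tetrahydropyranyl group is carried as a racemate and removed in step 10; the target has no stereocentre.
- Assumption: 2,4-dihydroxybenzaldehyde, 4-(methoxymethoxy)benzaldehyde, 4-bromoresorcinol and 1-bromo-4-(methoxymethoxy)benzene are purchased. The target is taken as the open quinone methide drawn; any reversible closure of the ring C ortho-hydroxyl onto the methylidene carbon is not treated separately.

Step 1
Reactants: 1 2,4-dihydroxybenzaldehyde
Product: 2 2-hydroxy-4-(tetrahydropyran-2-yloxy)benzaldehyde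
Conditions: 3,4-dihydro-2H-pyran, PPTS (cat.), CH2Cl2, rt
Reagents that add atoms: 3,4-dihydro-2H-pyran, C1=COCCC1
Why: Acid-catalysed tetrahydropyranylation should take the 4-hydroxyl only, because the 2-hydroxyl is hydrogen-bonded to the aldehyde; the acetal carbon forms as a racemate and is deleted in step 10.

Step 2
Reactants: 2 2-hydroxy-4-(tetrahydropyran-2-yloxy)benzaldehyde
Product: 3 2-formyl-5-(tetrahydropyran-2-yloxy)phenyl N,N-diethylcarbamate
Conditions: Et2NCOCl, K2CO3, MeCN, 70 °C
Reagents that add atoms: N,N-diethylcarbamoyl chloride, CCN(CC)C(Cl)=O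
Why: O-Carbamoylation of the phenoxide installs the directing group for the later ortho-lithiation under basic conditions that spare acetal and aldehyde.

Step 3
Reactants: 3 2-formyl-5-(tetrahydropyran-2-yloxy)phenyl N,N-diethylcarbamate
Product: 4 2-(hydroxymethyl)-5-(tetrahydropyran-2-yloxy)phenyl N,N-diethylcarbamate
Conditions: NaBH4, MeOH/THF, 0 °C; aq. NH4Cl
Reagents that add atoms: none
Why: Hydride reduction of the aldehyde leaves carbamate and acetal untouched, and a short, cold reaction should prevent carbamoyl transfer to the new alkoxide.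

Step 4
Reactants: 4 2-(hydroxymethyl)-5-(tetrahydropyran-2-yloxy)phenyl N,N-diethylcarbamate
Product: 5 2-[(tert-butyldimethylsilyloxy)methyl]-5-(tetrahydropyran-2-yloxy)phenyl N,N-diethylcarbamate
Conditions: TBSCl, imidazole, DMF, rt
Reagents that add atoms: tert-butyldimethylsilyl chloride, CC(C)(C)[Si](C)(C)Cl
Why: Imidazole-promoted silylation of the primary alcohol gives an ether that tolerates s-BuLi, LiAlH4 and CsF in MeCN and falls to acid in the last step.

Step 5
Reactants: 5 2-[(tert-butyldimethylsilyloxy)methyl]-5-(tetrahydropyran-2-yloxy)phenyl N,N-diethylcarbamate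
Product: 7 6-[(tert-butyldimethylsilyloxy)methyl]-3-(tetrahydropyran-2-yloxy)-2-(trimethylsilyl)phenyl N,N-diethylcarbamate, via aryllithium 6 (not isolated)
Conditions: s-BuLi, TMEDA, THF, −78 °C; then Me3SiCl, −78 °C to rt
Reagents that add atoms: chlorotrimethylsilane, C[Si](C)(C)Cl
Why: Directed ortho-metalation should occur at the only free position ortho to the carbamate, which lies between the carbamate and acetal oxygens and is favoured over the benzylic CH2; a cold silyl chloride quench precedes any anionic ortho-Fries shift.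

Step 6
Reactants: 7 6-[(tert-butyldimethylsilyloxy)methyl]-3-(tetrahydropyran-2-yloxy)-2-(trimethylsilyl)phenyl N,N-diethylcarbamate
Product: 8 6-[(tert-butyldimethylsilyloxy)methyl]-3-(tetrahydropyran-2-yloxy)-2-(trimethylsilyl)phenol
Conditions: LiAlH4, THF, 0 °C to reflux; H2O, aq. NaOH work-up
Reagents that add atoms: none
Why: Reductive cleavage of the aryl carbamate (hydride attack at the carbonyl, loss of phenoxide) frees the phenol under basic conditions that spare the aryl–silicon bond, the silyl ether and the acetal.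

Step 7
Reactants: 8 6-[(tert-butyldimethylsilyloxy)methyl]-3-(tetrahydropyran-2-yloxy)-2-(trimethylsilyl)phenol
Product: 9 6-[(tert-butyldimethylsilyloxy)methyl]-3-(tetrahydropyran-2-yloxy)-2-(trimethylsilyl)phenyl trifluoromethanesulfonate
Conditions: PhNTf2, DBU, MeCN, rt
Reagents that add atoms: N-phenylbis(trifluoromethanesulfonimide), O=S(=O)(N(c1ccccc1)S(=O)(=O)C(F)(F)F)C(F)(F)F
Why: O-Triflation of the hindered phenoxide with the triflimide under amidine base gives the ortho-silyl aryl triflate without acid that would endanger the acetal.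

Step 8
Reactants: 10 4-(methoxymethoxy)benzaldehyde
Product: 11 1-ethynyl-4-(methoxymethoxy)benzene
Conditions: dimethyl (1-diazo-2-oxopropyl)phosphonate, K2CO3, MeOH, rt
Reagents that add atoms: dimethyl (1-diazo-2-oxopropyl)phosphonate, COP(=O)(OC)C(=[N+]=[N-])C(C)=O
Why: Ohira–Bestmann homologation (Seyferth–Gilbert type) converts the aldehyde into the terminal alkyne under K2CO3/MeOH, to which the methoxymethyl ether is inert.

Step 9
Reactants: 9 6-[(tert-butyldimethylsilyloxy)methyl]-3-(tetrahydropyran-2-yloxy)-2-(trimethylsilyl)phenyl trifluoromethanesulfonate, 11 1-ethynyl-4-(methoxymethoxy)benzene, 12 carbon dioxide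
Product: 15 methyl 3-[(tert-butyldimethylsilyloxy)methyl]-2-{[4-(methoxymethoxy)phenyl]ethynyl}-6-(tetrahydropyran-2-yloxy)benzoate, via aryne 13 (not isolated), via cesium carboxylate 14 (not isolated)
Conditions: (IPr)CuCl (10 mol%; IPr = 1,3-bis(2,6-diisopropylphenyl)imidazol-2-ylidene), CsF (3 equiv), CO2 (1 atm), MeCN, 0 °C to rt; then MeI, rt
Reagents that add atoms: iodomethane, CI
Why: Fluoride removes the trimethylsilyl group and triflate leaves to give aryne 13; the acetylide of monovalent copper formed from 11 adds across the strained triple bond (carbocupration), the arylcopper inserts CO2, and cesium carboxylate 14 is methylated in the same flask. The closest known reaction type is the copper-catalysed three-component coupling of arynes, terminal alkynes and CO2, which otherwise runs on to isocoumarins; room temperature and immediate O-methylation should stop it at the open ester. No ring is closed and no stereocentre is formed. The step needs regioselectivity: the C2 acetal oxygen distorts the aryne inductively so that the acetylide carbon bonds to C6 (meta to oxygen) and copper sits on C1 beside the oxygen, and the rod-shaped acetylide should let this bias override the steric effect of the C5 CH2OSi group. It also needs CO2 capture to outrun protonation of the arylcopper, which dry MeCN under a CO2 atmosphere should secure; the alkyl silyl ether and both acetals are expected to tolerate CsF in MeCN at room temperature.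

Step 10
Reactants: 15 methyl 3-[(tert-butyldimethylsilyloxy)methyl]-2-{[4-(methoxymethoxy)phenyl]ethynyl}-6-(tetrahydropyran-2-yloxy)benzoate
Product: 16 methyl 3-[(tert-butyldimethylsilyloxy)methyl]-6-hydroxy-2-{[4-(methoxymethoxy)phenyl]ethynyl}benzoate
Conditions: PPTS (cat.), MeOH, rt
Reagents that add atoms: none
Why: Acid-catalysed transacetalisation to methanol removes the aryl tetrahydropyranyl ether under conditions too mild for the aryl methoxymethyl ether and, over a few hours at room temperature, for the primary silyl ether.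

Step 11
Reactants: 16 methyl 3-[(tert-butyldimethylsilyloxy)methyl]-6-hydroxy-2-{[4-(methoxymethoxy)phenyl]ethynyl}benzoate
Product: 17 methyl 3-[(tert-butyldimethylsilyloxy)methyl]-2-{[4-(methoxymethoxy)phenyl]ethynyl}-6-(trifluoromethanesulfonyloxy)benzoate
Conditions: Tf2O, pyridine, CH2Cl2, 0 °C
Reagents that add atoms: trifluoromethanesulfonic anhydride, O=S(=O)(OS(=O)(=O)C(F)(F)F)C(F)(F)F
Why: O-Triflation of the salicylate-type phenol turns C2 of ring A into the cross-coupling electrophile.

Step 12
Reactants: 18 4-bromoresorcinol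
Product: 19 1-bromo-2,4-bis(methoxymethoxy)benzene
Conditions: MeOCH2Cl, i-Pr2NEt, CH2Cl2, 0 °C to rt
Reagents that add atoms: chloromethyl methyl ether, COCCl
Why: Twofold O-alkylation of the resorcinol with the chloromethyl ether under amine base (Williamson-type acetal formation) protects both hydroxyls of the future ring C.

Step 13
Reactants: 19 1-bromo-2,4-bis(methoxymethoxy)benzene
Product: 21 2-[2,4-bis(methoxymethoxy)phenyl]-4,4,5,5-tetramethyl-1,3,2-dioxaborolane, via aryllithium 20 (not isolated)
Conditions: n-BuLi, THF, −78 °C; then 2-isopropoxy-4,4,5,5-tetramethyl-1,3,2-dioxaborolane, −78 °C to rt; H2O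
Reagents that add atoms: 2-isopropoxy-4,4,5,5-tetramethyl-1,3,2-dioxaborolane, CC(C)OB1OC(C)(C)C(C)(C)O1
Why: Bromine–lithium exchange at −78 °C followed by borylation of the aryllithium gives the pinacol boronate, the ortho acetal stabilising the aryllithium by chelation.

Step 14
Reactants: 17 methyl 3-[(tert-butyldimethylsilyloxy)methyl]-2-{[4-(methoxymethoxy)phenyl]ethynyl}-6-(trifluoromethanesulfonyloxy)benzoate, 21 2-[2,4-bis(methoxymethoxy)phenyl]-4,4,5,5-tetramethyl-1,3,2-dioxaborolane
Product: 22 methyl 4-[(tert-butyldimethylsilyloxy)methyl]-2',4'-bis(methoxymethoxy)-3-{[4-(methoxymethoxy)phenyl]ethynyl}biphenyl-2-carboxylate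
Conditions: Pd(OAc)2 (5 mol%), SPhos (10 mol%), K3PO4, toluene/H2O (10:1), 80 °C
Reagents that add atoms: none
Why: Suzuki–Miyaura coupling of the aryl triflate, activated by the ortho ester, with the electron-rich boronate under a dialkylbiarylphosphine–palladium catalyst forms the ring A–ring C bond; the internal alkyne, silyl ether and acetals are inert.

Step 15
Reactants: 22 methyl 4-[(tert-butyldimethylsilyloxy)methyl]-2',4'-bis(methoxymethoxy)-3-{[4-(methoxymethoxy)phenyl]ethynyl}biphenyl-2-carboxylate, 23 1-bromo-4-(methoxymethoxy)benzene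
Product: 26 {4-[(tert-butyldimethylsilyloxy)methyl]-2',4'-bis(methoxymethoxy)-3-{[4-(methoxymethoxy)phenyl]ethynyl}biphenyl-2-yl}bis[4-(methoxymethoxy)phenyl]methanol, via aryllithium 24 (not isolated), via diaryl ketone 25 (not isolated)
Conditions: 23 (4 equiv), n-BuLi (3.8 equiv), THF, −78 °C; then 22, −78 to 0 °C; H2O
Reagents that add atoms: none
Why: Twofold addition of the aryllithium (from bromine–lithium exchange) to the methyl ester through the ketone gives the triarylmethanol; nothing is enolisable, and a cold quench keeps the lithium alkoxide from adding to the neighbouring alkyne.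

Step 16
Reactants: 26 {4-[(tert-butyldimethylsilyloxy)methyl]-2',4'-bis(methoxymethoxy)-3-{[4-(methoxymethoxy)phenyl]ethynyl}biphenyl-2-yl}bis[4-(methoxymethoxy)phenyl]methanol
Product: 27 selaginellin F
Conditions: 3 M aq. HCl, MeOH/THF, 45 °C; then aq. NaHCO3
Reagents that add atoms: none
Why: Acid-catalysed acetal and silyl ether cleavage removes the five methoxymethyl groups and the silyl group, and the bis(4-hydroxyphenyl)carbinol then dehydrates to the quinone methide, while methanol traps the released formaldehyde as its dimethyl acetal and the primary benzylic alcohol is left alone.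

Compound list
1 | 2,4-dihydroxybenzaldehyde | O=Cc1ccc(O)cc1O | starting material
2 | 2-hydroxy-4-(tetrahydropyran-2-yloxy)benzaldehyde (racemic acetal) | O=Cc1ccc(OC2CCCCO2)cc1O | intermediate
3 | 2-formyl-5-(tetrahydropyran-2-yloxy)phenyl N,N-diethylcarbamate (racemic) | CCN(CC)C(=O)Oc1cc(OC2CCCCO2)ccc1C=O | intermediate
4 | 2-(hydroxymethyl)-5-(tetrahydropyran-2-yloxy)phenyl N,N-diethylcarbamate (racemic) | CCN(CC)C(=O)Oc1cc(OC2CCCCO2)ccc1CO | intermediate
5 | 2-[(tert-butyldimethylsilyloxy)methyl]-5-(tetrahydropyran-2-yloxy)phenyl N,N-diethylcarbamate (racemic) | CCN(CC)C(=O)Oc1cc(OC2CCCCO2)ccc1CO[Si](C)(C)C(C)(C)C | intermediate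
6 | aryllithium: 5 lithiated at the ring carbon between the carbamate and acetal oxygens | CCN(CC)C(=O)Oc1c([Li])c(OC2CCCCO2)ccc1CO[Si](C)(C)C(C)(C)C | intermediate (not isolated)
7 | 6-[(tert-butyldimethylsilyloxy)methyl]-3-(tetrahydropyran-2-yloxy)-2-(trimethylsilyl)phenyl N,N-diethylcarbamate (racemic) | CCN(CC)C(=O)Oc1c([Si](C)(C)C)c(OC2CCCCO2)ccc1CO[Si](C)(C)C(C)(C)C | intermediate
8 | 6-[(tert-butyldimethylsilyloxy)methyl]-3-(tetrahydropyran-2-yloxy)-2-(trimethylsilyl)phenol (racemic) | Oc1c([Si](C)(C)C)c(OC2CCCCO2)ccc1CO[Si](C)(C)C(C)(C)C | intermediate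
9 | 6-[(tert-butyldimethylsilyloxy)methyl]-3-(tetrahydropyran-2-yloxy)-2-(trimethylsilyl)phenyl trifluoromethanesulfonate (racemic) | CC(C)(C)[Si](C)(C)OCc1ccc(OC2CCCCO2)c([Si](C)(C)C)c1OS(=O)(=O)C(F)(F)F | intermediate
10 | 4-(methoxymethoxy)benzaldehyde | COCOc1ccc(C=O)cc1 | starting material
11 | 1-ethynyl-4-(methoxymethoxy)benzene | C#Cc1ccc(OCOC)cc1 | intermediate
12 | carbon dioxide | O=C=O | starting material
13 | aryne: 3-[(tert-butyldimethylsilyloxy)methyl]-6-(tetrahydropyran-2-yloxy)-1,2-didehydrobenzene | CC(C)(C)[Si](C)(C)OCC1=CC=C(OC2CCCCO2)C#C1 | intermediate (not isolated)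
14 | cesium 3-[(tert-butyldimethylsilyloxy)methyl]-2-{[4-(methoxymethoxy)phenyl]ethynyl}-6-(tetrahydropyran-2-yloxy)benzoate | [Cs+].[O-]C(=O)c1c(OC2CCCCO2)ccc(CO[Si](C)(C)C(C)(C)C)c1C#Cc1ccc(OCOC)cc1 | intermediate (not isolated)
15 | methyl 3-[(tert-butyldimethylsilyloxy)methyl]-2-{[4-(methoxymethoxy)phenyl]ethynyl}-6-(tetrahydropyran-2-yloxy)benzoate (racemic) | COC(=O)c1c(OC2CCCCO2)ccc(CO[Si](C)(C)C(C)(C)C)c1C#Cc1ccc(OCOC)cc1 | intermediate
16 | methyl 3-[(tert-butyldimethylsilyloxy)methyl]-6-hydroxy-2-{[4-(methoxymethoxy)phenyl]ethynyl}benzoate | COC(=O)c1c(O)ccc(CO[Si](C)(C)C(C)(C)C)c1C#Cc1ccc(OCOC)cc1 | intermediate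
17 | methyl 3-[(tert-butyldimethylsilyloxy)methyl]-2-{[4-(methoxymethoxy)phenyl]ethynyl}-6-(trifluoromethanesulfonyloxy)benzoate | COC(=O)c1c(OS(=O)(=O)C(F)(F)F)ccc(CO[Si](C)(C)C(C)(C)C)c1C#Cc1ccc(OCOC)cc1 | intermediate
18 | 4-bromoresorcinol (4-bromobenzene-1,3-diol) | Oc1ccc(Br)c(O)c1 | starting material
19 | 1-bromo-2,4-bis(methoxymethoxy)benzene | COCOc1ccc(Br)c(OCOC)c1 | intermediate
20 | [2,4-bis(methoxymethoxy)phenyl]lithium | [Li]c1ccc(OCOC)cc1OCOC | intermediate (not isolated)
21 | 2-[2,4-bis(methoxymethoxy)phenyl]-4,4,5,5-tetramethyl-1,3,2-dioxaborolane | COCOc1ccc(B2OC(C)(C)C(C)(C)O2)c(OCOC)c1 | intermediate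
22 | methyl 4-[(tert-butyldimethylsilyloxy)methyl]-2',4'-bis(methoxymethoxy)-3-{[4-(methoxymethoxy)phenyl]ethynyl}biphenyl-2-carboxylate | COC(=O)c1c(-c2ccc(OCOC)cc2OCOC)ccc(CO[Si](C)(C)C(C)(C)C)c1C#Cc1ccc(OCOC)cc1 | intermediate
23 | 1-bromo-4-(methoxymethoxy)benzene | COCOc1ccc(Br)cc1 | starting material
24 | [4-(methoxymethoxy)phenyl]lithium | [Li]c1ccc(OCOC)cc1 | intermediate (not isolated)
25 | {4-[(tert-butyldimethylsilyloxy)methyl]-2',4'-bis(methoxymethoxy)-3-{[4-(methoxymethoxy)phenyl]ethynyl}biphenyl-2-yl}[4-(methoxymethoxy)phenyl]methanone | O=C(c1ccc(OCOC)cc1)c1c(-c2ccc(OCOC)cc2OCOC)ccc(CO[Si](C)(C)C(C)(C)C)c1C#Cc1ccc(OCOC)cc1 | intermediate (not isolated)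
26 | {4-[(tert-butyldimethylsilyloxy)methyl]-2',4'-bis(methoxymethoxy)-3-{[4-(methoxymethoxy)phenyl]ethynyl}biphenyl-2-yl}bis[4-(methoxymethoxy)phenyl]methanol | OC(c1ccc(OCOC)cc1)(c1ccc(OCOC)cc1)c1c(-c2ccc(OCOC)cc2OCOC)ccc(CO[Si](C)(C)C(C)(C)C)c1C#Cc1ccc(OCOC)cc1 | intermediate
27 | selaginellin F, 4-{[2',4'-dihydroxy-4-(hydroxymethyl)-3-[(4-hydroxyphenyl)ethynyl]biphenyl-2-yl](4-hydroxyphenyl)methylidene}cyclohexa-2,5-dien-1-one (no stereocentre) | O=C1C=CC(=C(c2ccc(O)cc2)c2c(-c3ccc(O)cc3O)ccc(CO)c2C#Cc2ccc(O)cc2)C=C1 | target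

Total step count: 16. Longest linear sequence: 13 steps (steps 1–7, 9–11 and 14–16); steps 8, 12 and 13 are side branches.

Steps most likely to fail

Step 9. Three processes could defeat it: protonation of the arylcopper before it captures CO2 (plain hydroalkynylation), attack of the carboxylate on the neighbouring alkyne before methylation (lactonisation), and erosion of the regiochemistry by the C5 substituent. The fallback separates carbon–carbon bond formation at C6 from carboxylation at C1 and uses the known copper-catalysed bromoalkynylation of arynes. It sets out from 11 and 9: bromination of 11 (NBS, AgNO3 cat., acetone) gives 1-(bromoethynyl)-4-(methoxymethoxy)benzene F1. The aryne from 9 (CsF, CuBr cat., MeCN) should take up F1 with the same oxygen-directed regiochemistry to give {[3-bromo-2-{[4-(methoxymethoxy)phenyl]ethynyl}-4-(tetrahydropyran-2-yloxy)phenyl]methoxy}(tert-butyl)dimethylsilane F2. Bromine–lithium exchange (n-BuLi, THF, −78 °C) and quench with methyl chloroformate bring the sequence back to 15.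

Step 15. Addition to the ester, which has two ortho substituents, could stall before or at the ketone stage, leaving the aryllithium to attack elsewhere. The fallback replaces the ester by the more electrophilic aldehyde and adds the two aryl groups one at a time. It sets out from 22: reduction with i-Bu2AlH gives the benzylic alcohol {4-[(tert-butyldimethylsilyloxy)methyl]-2',4'-bis(methoxymethoxy)-3-{[4-(methoxymethoxy)phenyl]ethynyl}biphenyl-2-yl}methanol F3. Dess–Martin oxidation gives the corresponding biphenyl-2-carbaldehyde F4. One equivalent of 24 at −78 °C gives the racemic diarylmethanol {4-[(tert-butyldimethylsilyloxy)methyl]-2',4'-bis(methoxymethoxy)-3-{[4-(methoxymethoxy)phenyl]ethynyl}biphenyl-2-yl}[4-(methoxymethoxy)phenyl]methanol F5, whose stereocentre is erased by a second Dess–Martin oxidation to ketone 25, now isolated. A single further addition of 24, if needed as its organocerium reagent made with CeCl3, comes back to 26.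

Step 14. Slow coupling at the hindered position beside the ester could let the electron-rich boronate protodeboronate or the triflate hydrolyse in the aqueous base. The fallback is a Negishi coupling without water or base. It sets out from 19 and 17: bromine–lithium exchange of 19 to 20 and transmetalation with ZnCl2 give [2,4-bis(methoxymethoxy)phenyl]zinc chloride F6, which is coupled with 17 (Pd2(dba)3, SPhos, THF, 60 °C) to come back to 22.

Further compounds
F1 | step 9 | 1-(bromoethynyl)-4-(methoxymethoxy)benzene | BrC#Cc1ccc(OCOC)cc1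
F2 | step 9 | {[3-bromo-2-{[4-(methoxymethoxy)phenyl]ethynyl}-4-(tetrahydropyran-2-yloxy)phenyl]methoxy}(tert-butyl)dimethylsilane (racemic acetal) | CC(C)(C)[Si](C)(C)OCc1ccc(OC2CCCCO2)c(Br)c1C#Cc1ccc(OCOC)cc1
F3 | step 15 | {4-[(tert-butyldimethylsilyloxy)methyl]-2',4'-bis(methoxymethoxy)-3-{[4-(methoxymethoxy)phenyl]ethynyl}biphenyl-2-yl}methanol | OCc1c(-c2ccc(OCOC)cc2OCOC)ccc(CO[Si](C)(C)C(C)(C)C)c1C#Cc1ccc(OCOC)cc1
F4 | step 15 | 4-[(tert-butyldimethylsilyloxy)methyl]-2',4'-bis(methoxymethoxy)-3-{[4-(methoxymethoxy)phenyl]ethynyl}biphenyl-2-carbaldehyde | O=Cc1c(-c2ccc(OCOC)cc2OCOC)ccc(CO[Si](C)(C)C(C)(C)C)c1C#Cc1ccc(OCOC)cc1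
F5 | step 15 | {4-[(tert-butyldimethylsilyloxy)methyl]-2',4'-bis(methoxymethoxy)-3-{[4-(methoxymethoxy)phenyl]ethynyl}biphenyl-2-yl}[4-(methoxymethoxy)phenyl]methanol (racemic) | OC(c1ccc(OCOC)cc1)c1c(-c2ccc(OCOC)cc2OCOC)ccc(CO[Si](C)(C)C(C)(C)C)c1C#Cc1ccc(OCOC)cc1
F6 | step 14 | [2,4-bis(methoxymethoxy)phenyl]zinc chloride | Cl[Zn]c1ccc(OCOC)cc1OCOC
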